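**Retrosynthetic overview**
1. Target 24 ⇐ hydrolysis of the aryl ester and acetate ⇐ 3β-bromide ⇐ radical mono-debromination of a C3 gem-dibromide (axial H delivery) ⇐ C3 ketone ⇐ C3 alcohol.
2. The C3 alcohol, the trans-decalin, the C4/C10 quaternary centres, C9 and the exocyclic methylene come from one Cp2TiCl radical bicyclisation of epoxy-polyene 19. Ring A (C4–C5) forms first, then ring B (C10–C9).
3. 19 ⇐ cross-metathesis joining the epoxy-isopropenyl fragment 9 (forms C5=C10) to aryl diene 18.
4. 9 ⇐ Sharpless epoxygeraniol (7) + methallyl cuprate. Geraniol (6) is built from sulcatone (4), which comes from acetoacetate + prenyl bromide. 18 ⇐ Negishi coupling of a benzylzinc (from o-cresol-derived 15) with the ZACA-derived vinyl iodide 17.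

Assumption: the C4 epimer and any Z-alkene diastereomers are chromatographically separable, and the required isomer is carried forward.

**Route**

**Step 1**
Reactants: 1 methyl acetoacetate; 2 prenyl bromide
Product: 3 methyl 2-acetyl-5-methylhex-4-enoate
Conditions: NaOMe, MeOH, 0 °C → 65 °C
Reagents that add atoms: none
Why: Acetoacetate C-alkylation (SN2) on the primary allylic bromide.

**Step 2**
Reactants: 3
Product: 4 6-methylhept-5-en-2-one (sulcatone)
Conditions: 5 M KOH, EtOH/H2O, 80 °C; then H3O+, 80 °C
Reagents that add atoms: none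
Why: Saponification and β-keto-acid decarboxylation (ketonic hydrolysis).

**Step 3**
Reactants: 4
Product: 5 ethyl (2E)-3,7-dimethylocta-2,6-dienoate
Conditions: NaH, THF, 0 °C → rt; chromatography removes the ~10% Z isomer
Reagents that add atoms: triethyl phosphonoacetate, CCOP(=O)(OCC)CC(=O)OCC
Why: Horner–Wadsworth–Emmons olefination is E-selective and sets the C3=C4 geometry of the allylic alcohol.

**Step 4**
Reactants: 5
Product: 6 geraniol
Conditions: DIBAL-H, CH2Cl2, –78 °C
Reagents that add atoms: none
Why: 1,2-Reduction of the ester to the allylic alcohol; the two trisubstituted alkenes are untouched.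

**Step 5**
Reactants: 6
Product: 7 (2R,3R)-2,3-epoxygeraniol
Conditions: Ti(OiPr)4, D-(–)-DET, TBHP, 4 Å MS, CH2Cl2, –20 °C
Reagents that add atoms: tert-butyl hydroperoxide, CC(C)(C)OO (oxygen source)
Why: Sharpless asymmetric epoxidation is hydroxyl-directed and therefore selective for the 2,3-alkene; it sets C3 as R, which later fixes the absolute configuration of the cascade.

**Step 6**
Reactants: 7
Product: 8 epoxy tosylate
Conditions: TsCl, Et3N, DMAP (cat.), CH2Cl2, 0 °C
Reagents that add atoms: p-toluenesulfonyl chloride, Cc1ccc(cc1)S(=O)(=O)Cl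
Why: Primary alcohol tosylation leaves the epoxide intact.

**Step 7**
Reactants: 8
Product: 9 (3R,4R)-2-(but-3-enyl? no: 4-methylpent-3-enyl)-2-methyl-3-(3-methylbut-3-enyl)oxirane
Conditions: methallylMgCl, Li2CuCl4 (cat.), THF, –30 °C
Reagents that add atoms: methallylmagnesium chloride, C=C(C)C[Mg]Cl
Why: Cu-catalysed SN2 displacement of the tosylate; the symmetric methallyl nucleophile removes any α/γ regiochemistry issue and installs C1 and the C10=C5H2 isopropenyl end.

**Step 8**
Reactants: 10 o-cresol
Product: 11 4-bromo-2-methylphenol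
Conditions: NBS (1.0 equiv), CH2Cl2, –10 °C
Reagents that add atoms: N-bromosuccinimide, O=C1CCC(=O)N1Br
Why: Electrophilic aromatic bromination occurs para to the OH.

**Step 9**
Reactants: 11
Product: 12 methyl 4-hydroxy-3-methylbenzoate
Conditions: Pd(OAc)2, dppf, CO (10 bar), MeOH, Et3N, 100 °C
Reagents that add atoms: carbon monoxide, [C-]#[O+]; methanol, CO
Why: Pd-catalysed methoxycarbonylation of the aryl bromide, tolerant of the free phenol.

**Step 10**
Reactants: 12
Product: 13 methyl 3-bromo-4-hydroxy-5-methylbenzoate
Conditions: NBS (1.05 equiv), iPr2NH (cat.), CH2Cl2, –78 °C → rt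
Reagents that add atoms: NBS, O=C1CCC(=O)N1Br
Why: Ortho-selective phenol bromination at the single free ortho position (the para position is blocked).

**Step 11**
Reactants: 13
Product: 14 methyl 4-acetoxy-3-bromo-5-methylbenzoate
Conditions: Ac2O, pyridine, DMAP (cat.), rt
Reagents that add atoms: acetic anhydride, CC(=O)OC(C)=O
Why: Acetylation protects the phenol before radical benzylic bromination.

**Step 12**
Reactants: 14
Product: 15 methyl 4-acetoxy-3-bromo-5-(bromomethyl)benzoate
Conditions: NBS, AIBN (cat.), PhCF3, 85 °C
Reagents that add atoms: NBS, O=C1CCC(=O)N1Br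
Why: Wohl–Ziegler benzylic bromination; the arene is electron-poor so ring bromination is suppressed.

**Step 13**
Reactants: 16 hex-5-en-1-yne
Product: 17 (E)-1-iodo-2-methylhexa-1,5-diene
Conditions: Me3Al, Cp2ZrCl2 (cat.), CH2Cl2, 0 °C → rt; then I2, THF, –30 °C
Reagents that add atoms: trimethylaluminium, C[Al](C)C; iodine, II
Why: Negishi Zr-catalysed carboalumination adds Me and Al syn across the alkyne, so Al and the chain are trans and iodination gives the E-vinyl iodide; the isolated terminal alkene is untouched.

**Step 14**
Reactants: 15; 17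
Product: 18 methyl 4-acetoxy-3-bromo-5-[(E)-3-methylhepta-2,6-dien-1-yl]benzoate
Conditions: (i) Zn dust, LiCl, THF, 25 °C (benzylzinc); (ii) 17, Pd(PPh3)4 (5 mol%), THF, 40 °C
Reagents that add atoms: none
Why: Negishi sp3–sp2 coupling keeps the alkene geometry, and the ArBr, ester and acetate survive the zinc reagent.

**Step 15**
Reactants: 9; 18 (2–3 equiv)
Product: 19 epoxy-polyene (E)-C5=C10
Conditions: Hoveyda–Grubbs II (5 mol%), CH2Cl2, 40 °C, ethylene removed under slight vacuum
Reagents that add atoms: none
Why: Cross-metathesis of the 1,1-disubstituted alkene of 9 with the monosubstituted alkene of 18 gives the E-trisubstituted C5=C10 alkene (E:Z about 4:1, separated on AgNO3–silica); the prenyl alkene, the other trisubstituted alkene and the epoxide are spectators.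

**Step 16**
Reactants: 19
Product: 20 methyl 4-acetoxy-3-bromo-5-{[(3R-hydroxy) trans-decalin with exocyclic methylene]methyl}benzoate (3β-alcohol)
Conditions: Cp2TiCl2 (20 mol%), Mn dust, 2,4,6-collidine, TMSCl, THF, 25 °C; then 1 M HCl/THF, 10 min
Reagents that add atoms: none
Why: Proposed new method: Cp2TiCl opens the trisubstituted (3R,4R)-epoxide at the tertiary C4–O bond to give a tertiary radical, which cyclises 6-endo onto C5=C10 and then 6-endo onto C9=C8 through chair–chair transition states with C3–OTi equatorial. This fixes the trans-decalin, the axial C10 methyl, axial H9 and equatorial C11. The final tertiary radical is captured by Ti(III) and β-H-eliminated to the exocyclic methylene, while the prenyl alkene is a spectator because 4-exo/5-endo closure is disfavoured. The closest known reaction is Cp2TiCl epoxypolyene cyclisation, but here the epoxide is internal and unsymmetrical, so C4 (Me axial/chain equatorial) is only partly controlled and the C4 epimer is removed by HPLC.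

**Step 17**
Reactants: 20
Product: 21 C3 ketone
Conditions: Dess–Martin periodinane, NaHCO3, CH2Cl2, 0 °C → rt
Reagents that add atoms: none
Why: Mild oxidation of the hindered secondary alcohol leaves the alkenes, bromide and esters alone; the C3 stereocentre is reset in step 19.

**Step 18**
Reactants: 21
Product: 22 3,3-dibromide
Conditions: (PhO)3P (1.2 equiv), Br2 (1.2 equiv, pre-mixed at –78 °C), Et3N, CH2Cl2, –78 °C → 25 °C
Reagents that add atoms: bromine, BrBr
Why: The phosphite–bromine adduct converts C=O into CBr2 without free Br2, so the prenyl and exocyclic alkenes are spared.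

**Step 19**
Reactants: 22
Product: 23 protected 3β-bromide
Conditions: Bu3SnH (1.0 equiv), Et3B (0.1 equiv), air (trace), toluene, –40 → 0 °C
Reagents that add atoms: none
Why: Proposed new method: Bu3Sn• abstracts one Br and the C3 radical takes H from Bu3SnH on its less hindered axial α-face (anti to the axial 4-Me and 10-Me, away from the gauche C4 substituents). This leaves Br equatorial (3β), by analogy with stannane reduction of gem-dihalocycloalkanes, which gives the more hindered halide; ArBr, the alkenes and the ester are untouched under these mild conditions.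

**Step 20**
Reactants: 23
Product: 24 callophycoic acid H
Conditions: LiOH·H2O, THF/MeOH/H2O, 25 → 40 °C
Reagents that add atoms: water, O
Why: Saponification cleaves the phenyl acetate and the methyl ester, while the neopentylic secondary bromide and both alkenes are untouched.

**Compound list**

| No. | Name | SMILES | Role |
|---|---|---|---|
| 1 | methyl acetoacetate | CC(=O)CC(=O)OC | starting material |
| 2 | prenyl bromide | CC(C)=CCBr | starting material |
| 3 | methyl 2-acetyl-5-methylhex-4-enoate | CC(=O)C(CC=C(C)C)C(=O)OC | intermediate |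
| 4 | 6-methylhept-5-en-2-one | CC(=O)CCC=C(C)C | intermediate |
| 5 | ethyl (2E)-3,7-dimethylocta-2,6-dienoate | CCOC(=O)/C=C(\C)CCC=C(C)C | intermediate |
| 6 | geraniol | OC/C=C(\C)CCC=C(C)C | intermediate |
| 7 | (2R,3R)-2,3-epoxygeraniol | OC[C@H]1O[C@]1(C)CCC=C(C)C | intermediate |
| 8 | epoxy tosylate of 7 | Cc1ccc(cc1)S(=O)(=O)OC[C@H]1O[C@]1(C)CCC=C(C)C | intermediate |
| 9 | (3R,4R)-epoxy-isopropenyl fragment | C=C(C)CC[C@H]1O[C@]1(C)CCC=C(C)C | intermediate |
| 10 | o-cresol | Cc1ccccc1O | starting material |
| 11 | 4-bromo-2-methylphenol | Cc1cc(Br)ccc1O | intermediate |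
| 12 | methyl 4-hydroxy-3-methylbenzoate | COC(=O)c1ccc(O)c(C)c1 | intermediate |
| 13 | methyl 3-bromo-4-hydroxy-5-methylbenzoate | COC(=O)c1cc(C)c(O)c(Br)c1 | intermediate |
| 14 | methyl 4-acetoxy-3-bromo-5-methylbenzoate | COC(=O)c1cc(C)c(OC(C)=O)c(Br)c1 | intermediate |
| 15 | methyl 4-acetoxy-3-bromo-5-(bromomethyl)benzoate | COC(=O)c1cc(CBr)c(OC(C)=O)c(Br)c1 | intermediate |
| 16 | hex-5-en-1-yne | C#CCCC=C | starting material |
| 17 | (E)-1-iodo-2-methylhexa-1,5-diene | I/C=C(\C)CCC=C | intermediate |
| 18 | aryl diene | COC(=O)c1cc(C/C=C(\C)CCC=C)c(OC(C)=O)c(Br)c1 | intermediate |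
| 19 | epoxy-polyene (cascade precursor) | COC(=O)c1cc(C/C=C(\C)CC/C=C(\C)CC[C@H]2O[C@]2(C)CCC=C(C)C)c(OC(C)=O)c(Br)c1 | intermediate |
| 20 | 3β-hydroxy decalin | C=C1CC[C@@H]2[C@@](C)(CCC=C(C)C)[C@H](O)CC[C@@]2(C)[C@@H]1Cc1cc(C(=O)OC)cc(Br)c1OC(C)=O | intermediate |
| 21 | C3 ketone | C=C1CC[C@@H]2[C@@](C)(CCC=C(C)C)C(=O)CC[C@@]2(C)[C@@H]1Cc1cc(C(=O)OC)cc(Br)c1OC(C)=O | intermediate |
| 22 | 3,3-dibromide | C=C1CC[C@@H]2[C@@](C)(CCC=C(C)C)C(Br)(Br)CC[C@@]2(C)[C@@H]1Cc1cc(C(=O)OC)cc(Br)c1OC(C)=O | intermediate |
| 23 | protected callophycoic acid H | C=C1CC[C@@H]2[C@@](C)(CCC=C(C)C)[C@H](Br)CC[C@@]2(C)[C@@H]1Cc1cc(C(=O)OC)cc(Br)c1OC(C)=O | intermediate |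
| 24 | callophycoic acid H | C=C1CC[C@@H]2[C@@](C)(CCC=C(C)C)[C@H](Br)CC[C@@]2(C)[C@@H]1Cc1cc(C(=O)O)cc(Br)c1O | target |

**Total steps:** 20
**Longest linear sequence:** 13 (steps 1–7, 15–20)

**Three steps most likely to fail**
1. **Step 16 (Ti(III) bicyclisation).** C4 is set with little selectivity because Me and the chain are sterically similar, and exo/endo alkene mixtures are possible. Fallback that changes the approach: run a Lewis-acid epoxide-initiated cationic cyclisation of 19 (MeAlCl2), where the E-alkene geometry controls C4, or a bromonium-initiated polyene cyclisation of the epoxide-free triene.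
2. **Steps 18–19 (gem-dibromination, then axial-H mono-reduction).** The hindered ketone may brominate poorly or brominate the alkenes, and the H-delivery selectivity may be low. Fallback that changes the approach: form C3–Br directly in a bromonium-initiated (Snyder-type) cyclisation of the epoxide-free polyene, where the anti addition sets the equatorial bromide.
3. **Step 15 (cross-metathesis).** Type III/type I coupling may give low yield and E/Z mixtures, and the terminal alkene of 18 may homodimerise. Fallback that changes the approach: assemble the C5=C10 alkene by ZACA–Negishi coupling on an epoxide-free diene fragment, and introduce the chiral epoxide later by asymmetric epoxidation.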